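Every unit of solid reagent stays countable: still solid, or partner, or quenched reagent, or coupled to dissolved substrate, with one unit in each target and in each side product. Every unit of protic impurity is free or sits in quenched reagent. This is a plain mass balance, and subtracting the two balances cancels quenched reagent. What stands is charged solid reagent minus charged protic impurity, 1.05 M − 0.750 M = 0.300 M, the surplus:

c(coupled) = surplus + c(protic impurity) − c(partner) − c(solid reagent)

| setting | gamma | flask |
|---|---|---|
| solid substrate | 1.5 M | 1.5 M |
| protic impurity | 0.75 M | 0.750 M |
| solid reagent | 1.6 M | 1.05 M |
| remark | run made earlier |  |
| time |  | 12 h |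

gamma run (percent of the solid substrate charged)

| time / min | target / % | dissolved substrate / % |
|---|---|---|
| 12.0 | 0.2 | 0.2 |
| 25.0 | 0 | 1.4 |
| 40.0 | 0 | 2.8 |
| 50.0 | 0.1 | 2.6 |
| 60.0 | 0 | 3.9 |
| 80.0 | 0.5 | 5.1 |

(scatter of a reading: 0.3 percentage points)

- a species is counted by the solid substrate in it: one side product or homo dimer counts as two
- given per volume of solution although it is solid: solid substrate, solid reagent
- steps under discussion: dissolved substrate + target -> side product; 2 solid substrate -> homo dimer; dissolved substrate + partner -> target; solid substrate <-> dissolved substrate; partner + protic impurity -> quenched reagent; solid reagent <-> partner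
- at the start none of the solid substrate is in solution
- at the start none of the solid reagent is in solution
- dissolved substrate means what is dissolved; the solid is not counted in it

- target at 12 h, in percent of the solid substrate charged
- concentration of dissolved substrate in solution at 12 h, in percent of saturation

In the first instants the right side is zero, since the charges cancel the surplus exactly. The early stretch can be read from the gamma run: by 80.0 min dissolved substrate has reached 5.1 %, while target reads 0.5 %, with a scatter of 0.3 percentage points. Coupling is barely readable there, and dissolved substrate is still rising. The asked time lies 9.00 times as far out. My own reckoning commits to a balance for one case rather than a yield. If the protic impurity takes its whole charge and both forms of reagent are used up, coupled partner equals the surplus, 20.0 % of the solid substrate charged, and target stands below that by what has gone on to side product. It gives no figure for saturation.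

The forecast says 14 % and 75 %, reasoning that the surplus “caps target at 20% of charged substrate”.

The flask gives 11.3 % and 19.0 %: the two agree on target within the margin and part on saturation.

    dissolved substrate + target → side product (k = 0.0170 M⁻¹ min⁻¹)
    2 solid substrate → homo dimer (k = 2.60 × 10⁻⁴ M⁻¹ min⁻¹)
    dissolved substrate + partner → target (k = 0.0390 M⁻¹ min⁻¹)
    solid substrate ⇌ dissolved substrate, rate k4*(cs4 - [dissolved substrate]) while solid is left; crystals form when [dissolved substrate] > cs4 (solubility = 0.690 M, k = 0.00150 min⁻¹)
    partner + protic impurity → quenched reagent (k = 0.0240 M⁻¹ min⁻¹)
    solid reagent ⇌ partner, rate k6*(cs6 - [partner]) while solid is left; crystals form when [partner] > cs6 (solubility = 0.530 M, k = 0.00310 min⁻¹)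

At 12.0 h this flask still holds 24.7 % of its protic impurity, with partner at 0.118 M and 4.53 % of its solid reagent, so

c(coupled) = 0.320 M

This is 21.3 % of the solid substrate charged, and it equals target plus half the side product. A neighbouring flask, charged with 0.90 M of solid substrate, keeps the surplus and the same remainders (24.7 %, 0.118 M, 4.53 %), so the line gives 35.6 % of its charge. Its target plus half its side product comes to 35.6 %, with target at 18.9 %.

All runs stem from a simulated flask for substances that don't exist, noise included.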